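(The numbers in the tables stem from a simulated flask with constants of no real substance; noise was put on by code.)

At 2.50 min in the winter run there is a leftover: the left-handed substrate is down 16 percentage points, but left-handed product shows 7.8 %, so 8.1 points went somewhere else.

all flasks: left-handed substrate 1.1 M; right-handed substrate 1.1 M
- winter: partner 1.2 equiv; free catalyst 0.67 mol%; added ligand 15 mM; run made earlier
- spring: partner 1.2 equiv; free catalyst 1.5 mol%; added ligand 15 mM; run made earlier
- midnight: partner 1.2 equiv; free catalyst 1 mol%; added ligand 22 mM; run made earlier
- flask: partner 1.20 equiv; free catalyst 1 mol%; added ligand 15 mM

| run | time / min | left-handed product / % | left-handed substrate / % |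
|---|---|---|---|
| winter | 0.200 | 1.1 | 48.7 |
| winter | 0.417 | 2.6 | 45.8 |
| winter | 1.00 | 4.3 | 40.0 |
| winter | 2.50 | 7.8 | 34.1 |
| spring | 0.667 | 6.8 | 35.1 |
| spring | 1.33 | 10.1 | 29.2 |
| spring | 2.00 | 12.2 | 25.5 |
| spring | 2.50 | 12.3 | 23.6 |
| midnight | 0.667 | 4.3 | 42.5 |
| midnight | 1.33 | 6.8 | 37.1 |
| midnight | 2.00 | 7.8 | 33.7 |
| midnight | 2.50 | 8.5 | 31.3 |

(scatter of a reading: 0.5 percentage points)

- free catalyst is single-handed; left-handed substrate and right-handed substrate are mirror images of each other, charged as a racemate, each of them at the stated concentration
- the numbers in the tables scatter with a standard deviation of 0.5 percentage points
- no earlier run changes the charge of partner; that part of a forecast is a guess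

- apparent order in free catalyst when 20 % of the left-handed substrate and right-handed substrate together are converted (percent change of the rate of making left-handed product for one percent more free catalyst charged)
- apparent order in partner when 20 % of the left-handed substrate and right-handed substrate together are converted (percent change of the rate of making left-handed product for one percent more partner charged)

I take that leftover as a sign that the partner is shared, and I suppose that each unit of either substrate converted, by whatever road, takes one partner. The 1.20 equiv are counted on the left-handed substrate, but an equal charge of right-handed substrate stands beside it. So the partner covers 60.0 % of both together, less than the whole, which makes it the limiting reagent. At 20 % conversion, 66.7 % of the partner is still present. Charge a little more and the amount used stays the same, so the gain lands on what remains. Charged over present comes to 1.50, and this ratio, partner charged over partner present at the chosen conversion, is my partner lever. If the rate at that conversion is first order in present partner and hangs on the partner charge in no other way, the lever is the order asked for.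

That "if" is the weak link, and no run varies the partner. Still, in the spring run the slope of left-handed substrate falls 2.34-fold from the first pair of readings to the last. Over the same span the mean left-handed substrate of each pair falls 1.31-fold, and my reckoned partner, on the assumption that right-handed substrate stands level with left-handed substrate, falls 2.67-fold. In the spring run the slope follows my reckoned partner more closely than the left-handed substrate, though roughly, given the scatter. I commit to 1.50 for the apparent order in partner.

The forecast gives 1.4 for the catalyst, which I take over, and 0.5 for the partner, saying “Partner was never varied, so its order is a guess”. There my number differs.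

The flask gives an apparent order of 1.3 in free catalyst and 1.5 in partner.

    free catalyst + left-handed substrate ⇌ catalyst intermediate A (K = 0.390 M⁻¹, k = 140 M⁻¹ s⁻¹)
    free catalyst + right-handed substrate ⇌ catalyst intermediate B (K = 2.80 M⁻¹, k = 130 M⁻¹ s⁻¹)
    partner + catalyst intermediate A → free catalyst + left-handed product (k = 4.80 M⁻¹ s⁻¹)
    partner + catalyst intermediate B → free catalyst + right-handed product (k = 2.30 M⁻¹ s⁻¹)
    free catalyst + added ligand ⇌ idle complex, settled at all times (K = 530 M⁻¹)
    left-handed substrate ⇌ right-handed substrate (k = 0.180 s⁻¹)

At 40.0 min the flask holds partner at 0 %, with left-handed product at 13.9 % and right-handed product at 46.1 %. At 4.00 min the two products stand at 11.9 % and 39.5 %, which puts the lever at 6.98, with partner at 14.3 % of its charge.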